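The cyclohexane ring (C1H2–C2H2–C3HBr–C4Me2–C5H–C10(Me)O) is read as a masked cyclohexanone: the oxygen-bearing C10 and the bromine-bearing C3 are 1,4-related, with the quaternary C4 next to C3. A triflimide-catalysed Diels–Alder reaction of the 2-silyloxydiene from mesityl oxide (C1=C10–C5=C4) with methyl acrylate (C2=C3) forms the C1–C2 and C3–C4 bonds in one operation, builds the gem-dimethyl centre and leaves a regiodefined silyl enol ether at C10=C5. Its precursor is this acyclic diene. The enol ether then takes up the glycerate-derived side chain; a bridged ketal relays that stereocentre to C10 and C5, and the C3 ester is finally exchanged for bromine.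

Key step: step 2

Remark (locants): the side chain and oxepane carbons are C6H2, C7, C8 (carrying the exocyclic CH2), C9 and C12 (the CH2X carbon on C9); the ring oxygen joins C9 and C10.
Remark (stereochemistry): the key step gives 4 as a racemate at C3 only; this centre is carried as an epimeric mixture and erased in step 10, so every lasting stereocentre derives from the (S)-glycerate ester 5.

Step 1
Reactants: 1 mesityl oxide (4-methylpent-3-en-2-one)
Product: 2 tert-butyl(dimethyl)[(4-methylpenta-1,3-dien-2-yl)oxy]silane
Conditions: TBSOTf, Et3N, CH2Cl2, 0 °C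
Reagents that add atoms: tert-butyldimethylsilyl trifluoromethanesulfonate, CC(C)(C)[Si](C)(C)OS(=O)(=O)C(F)(F)F
Why: Soft enolisation (silyl triflate and amine) removes a proton of the acetyl methyl group and should give the cross-conjugated 2-silyloxydiene; no stereocentre is formed.

Step 2
Reactants: 2 tert-butyl(dimethyl)[(4-methylpenta-1,3-dien-2-yl)oxy]silane; 3 methyl acrylate
Product: 4 methyl 4-[(tert-butyldimethylsilyl)oxy]-2,2-dimethylcyclohex-3-ene-1-carboxylate (racemic)
Conditions: Tf2NH (5 mol %), CH2Cl2, −78 → −40 °C; Et3N quench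
Reagents that add atoms: none
Why: Tf2NH protodesilylates a trace of 2 to TBSNTf2, which silylates the acrylate carbonyl; the CH2 terminus of the silyl enol ether (C1) adds to the acrylate β-carbon (C2) in a Mukaiyama–Michael step, and the silyl ketene acetal so formed closes onto the CMe2 terminus (C4) of the silyloxy-allyl cation, so both bonds form in one operation and the silyl group stays on the C10 oxygen. The closest known reaction type is the triflimide-catalysed (or AlBr3/AlMe3-catalysed) Diels–Alder reaction of hindered 2-silyloxydienes bearing a cis substituent at the diene terminus with acrylates and enones. The six-membered ring is closed by the second C–C bond formation, a 6-(enolexo)-endo-trig Michael-type closure that completes a formal [4+2] cycloaddition. The only new stereocentre, the ester-bearing C3, has no control element, forms as a racemate and is erased in step 10; C4 is quaternary but not stereogenic. The step needs the 1,4 ("para") orientation of ester and silyloxy carbon and ring closure in preference to an open-chain Michael adduct or a [2+2] product. The first is secured by the polarisation of the 2-silyloxydiene (C1 nucleophilic), the second by the tertiary, oxygen-stabilised cation at C4 held five atoms from the ketene acetal carbon.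

Step 3
Reactants: 5 methyl (S)-2,2-dimethyl-1,3-dioxolane-4-carboxylate
Product: 6 (S)-N-methoxy-N,2,2-trimethyl-1,3-dioxolane-4-carboxamide
Conditions: MeNH(OMe)·HCl, i-PrMgCl, THF, −20 °C
Reagents that add atoms: N,O-dimethylhydroxylamine hydrochloride, CNOC.Cl
Why: Aminolysis of the ester by the chloromagnesium amide should give the Weinreb amide without touching the acetonide or the α-stereocentre.

Step 4
Reactants: 6 (S)-N-methoxy-N,2,2-trimethyl-1,3-dioxolane-4-carboxamide
Product: 7 (S)-1-(2,2-dimethyl-1,3-dioxolan-4-yl)prop-2-en-1-one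
Conditions: CH2=CHMgBr, THF, 0 °C; inverse quench into cold aq. HCl
Reagents that add atoms: vinylmagnesium bromide, C=C[Mg]Br
Why: Weinreb ketone synthesis: the chelated tetrahedral intermediate prevents over-addition, the acidic inverse quench keeps the released amine from adding to the enone, and the α-alkoxy stereocentre is not enolised at 0 °C.

Step 5
Reactants: 4 methyl 4-[(tert-butyldimethylsilyl)oxy]-2,2-dimethylcyclohex-3-ene-1-carboxylate; 7 (S)-1-(2,2-dimethyl-1,3-dioxolan-4-yl)prop-2-en-1-one
Product: 9 methyl 3-{3-[(4S)-2,2-dimethyl-1,3-dioxolan-4-yl]-3-oxopropyl}-2,2-dimethyl-4-oxocyclohexane-1-carboxylate (C3 and C5 epimers), via C8 silyl enol ether 8 (not isolated)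
Conditions: Tf2NH (5 mol %), CH2Cl2, −78 °C; then 0.5 M aq. HCl, THF, 0 °C (brief)
Reagents that add atoms: none
Why: Mukaiyama–Michael addition: the regiodefined silyl enol ether attacks the unsubstituted β-carbon of the silyl-activated vinyl ketone through C5, with silyl transfer to the acceptor oxygen; C5 forms without control and is corrected in step 7.

Step 6
Reactants: 9 methyl 3-{3-[(4S)-2,2-dimethyl-1,3-dioxolan-4-yl]-3-oxopropyl}-2,2-dimethyl-4-oxocyclohexane-1-carboxylate
Product: 10 methyl 3-{3-[(4R)-2,2-dimethyl-1,3-dioxolan-4-yl]but-3-en-1-yl}-2,2-dimethyl-4-oxocyclohexane-1-carboxylate (C3 and C5 epimers)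
Conditions: Ph3PCH3Br (1.2 equiv), KN(SiMe3)2 (1.1 equiv), THF, −78 → 0 °C
Reagents that add atoms: methyltriphenylphosphonium bromide, C[P+](c1ccccc1)(c1ccccc1)c1ccccc1.[Br-]
Why: Wittig methylenation should be selective for the acyclic α-alkoxy ketone C8 over the ring ketone C10, which is flanked by the branched C5 and the quaternary C4; the low temperature avoids aldol closure of the 1,5-diketone (the descriptor at C9 changes by CIP priority only).

Step 7
Reactants: 10 methyl 3-{3-[(4R)-2,2-dimethyl-1,3-dioxolan-4-yl]but-3-en-1-yl}-2,2-dimethyl-4-oxocyclohexane-1-carboxylate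
Product: 12 (5S,9R,10S) bridged ketal in which C10 is bonded to the C9 and C12 oxygens (dioxabicyclo[4.2.1]nonane fused to the cyclohexane at C5–C10; C8 methylidene; C3 CO2Me epimers), via keto diol 11 (not isolated)
Conditions: CSA (10 mol %), H2O (trace), PhMe, 60 °C, acetone distilled off
Reagents that add atoms: none
Why: Acid-catalysed transketalisation: the 1,2-diol freed from the acetonide closes onto the C10 ketone to the bridged bicyclic ketal, whose C9–C12 bridge dictates the C10 configuration, while reversible enol ether formation should equilibrate C5 to the trans-fused (5S) epimer that keeps C4 equatorial on the seven-membered ring.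

Step 8
Reactants: 12 (5S,9R,10S) bridged ketal
Product: 13 methyl (2R,5aS,9aS)-2-(hydroxymethyl)-6,6,9a-trimethyl-3-methylidenedecahydro-1-benzoxepine-7-carboxylate (C3 ester epimers; locants: 5S,9R,10S)
Conditions: AlMe3 (4 equiv), PhMe, −78 → 0 °C; then 1 M aq. HCl, 0 °C
Reagents that add atoms: trimethylaluminium, C[Al](C)C
Why: Alkylative cleavage of a bicyclic ketal by an organoaluminium reagent: AlMe3 binds the less hindered primary ketal oxygen, the C10–O bond to it ionises to the oxepanyl oxocarbenium ion and methyl is delivered within the ion pair to the face that oxygen has left (retention), so C10 is set with methyl cis to the C12 carbinol and the oxepane is kept.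

Step 9
Reactants: 13 methyl ester of the oxepane alcohol
Product: 14 (2R,5aS,9aS)-2-(hydroxymethyl)-6,6,9a-trimethyl-3-methylidenedecahydro-1-benzoxepine-7-carboxylic acid (C3 epimers)
Conditions: KOH, MeOH–H2O, 80 °C; then aq. HCl to pH 3
Reagents that add atoms: potassium hydroxide, [K+].[OH-]
Why: Saponification of the hindered ester; the tertiary ether, the 1,1-disubstituted alkene and the primary alcohol are stable to hydroxide, and epimerisation at C3 is without consequence.

Step 10
Reactants: 14 hydroxy acid
Product: 16 (2R,5aS,9aS)-2-(hydroxymethyl)-6,6,9a-trimethyl-3-methylideneoctahydro-1-benzoxepin-7(2H)-one, via α-hydroperoxy acid 15 (not isolated)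
Conditions: LiN(i-Pr)2 (3.5 equiv), THF–DMPU, −78 → 25 °C; O2, −78 °C; then aq. HCl work-up, PhMe, 40 °C
Reagents that add atoms: dioxygen, O=O
Why: Oxidative decarboxylation: the carboxylate α-anion is oxygenated by O2 to the α-hydroperoxy acid, which loses CO2 and water to give the C3 ketone and thereby clears the stereo-mixture at C3.

Step 11
Reactants: 16 hydroxy ketone
Product: 17 (2R,5aS,7R,9aS)-2-(hydroxymethyl)-6,6,9a-trimethyl-3-methylidenedecahydro-1-benzoxepin-7-ol (axial C3 alcohol; locants: 3R,5S,9R,10S)
Conditions: LiBH(s-Bu)3 (2.5 equiv), THF, −78 °C; then aq. NH4Cl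
Reagents that add atoms: none
Why: The bulky trialkylborohydride attacks the C3 ketone along the equatorial trajectory, as in 4,4-dimethyl-3-oxo terpenoids, and should give the axial (3R) alcohol needed for inversion.

Step 12
Reactants: 17 diol
Product: 18 (2R,5aS,7S,9aS)-7-bromo-2-(bromomethyl)-6,6,9a-trimethyl-3-methylidenedecahydro-1-benzoxepine
Conditions: CBr4, PPh3, CH2Cl2, 0 °C; then PhMe, 60 °C
Reagents that add atoms: carbon tetrabromide, BrC(Br)(Br)Br
Why: Appel reaction: both alkoxyphosphonium ions are displaced by bromide in SN2 fashion, the primary one without stereochemical consequence and the axial C3 one with inversion to the equatorial (3S) bromide.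

Step 13
Reactants: 18 dibromide
Product: 19 (2R,4R,5aS,7S,9aS)-7-bromo-2-(bromomethyl)-6,6,9a-trimethyl-3-methylidenedecahydro-1-benzoxepin-4-ol (target; locants: 3S,5S,7R,9R,10S)
Conditions: SeO2 (0.5 equiv), t-BuOOH (3 equiv), CH2Cl2, 0 → 25 °C
Reagents that add atoms: selenium dioxide, O=[Se]=O; tert-butyl hydroperoxide, CC(C)(C)OO
Why: SeO2 allylic hydroxylation (ene reaction, then [2,3]-sigmatropic shift) of the 1,1-disubstituted alkene oxidises the allylic CH2 (C7) in preference to the oxygen-substituted CH (C9) and keeps the exocyclic double bond; attack on the ring face opposite to the C10 methyl and the C9 bromomethyl group should give the (7R) alcohol.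

Compound list

1 | mesityl oxide (4-methylpent-3-en-2-one) | CC(=O)C=C(C)C | starting material
2 | tert-butyl(dimethyl)[(4-methylpenta-1,3-dien-2-yl)oxy]silane | C=C(O[Si](C)(C)C(C)(C)C)C=C(C)C | intermediate
3 | methyl acrylate | C=CC(=O)OC | starting material
4 | methyl 4-[(tert-butyldimethylsilyl)oxy]-2,2-dimethylcyclohex-3-ene-1-carboxylate (racemic) | COC(=O)C1CCC(O[Si](C)(C)C(C)(C)C)=CC1(C)C | intermediate
5 | methyl (S)-2,2-dimethyl-1,3-dioxolane-4-carboxylate | COC(=O)[C@@H]1COC(C)(C)O1 | starting material
6 | (S)-N-methoxy-N,2,2-trimethyl-1,3-dioxolane-4-carboxamide | CON(C)C(=O)[C@@H]1COC(C)(C)O1 | intermediate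
7 | (S)-1-(2,2-dimethyl-1,3-dioxolan-4-yl)prop-2-en-1-one | C=CC(=O)[C@@H]1COC(C)(C)O1 | intermediate
8 | C8 tert-butyldimethylsilyl enol ether of 9 (not isolated; C3 and C5 epimers) | COC(=O)C1CCC(=O)C(CC=C(O[Si](C)(C)C(C)(C)C)[C@@H]2COC(C)(C)O2)C1(C)C | intermediate
9 | methyl 3-{3-[(4S)-2,2-dimethyl-1,3-dioxolan-4-yl]-3-oxopropyl}-2,2-dimethyl-4-oxocyclohexane-1-carboxylate (C3 and C5 epimers) | COC(=O)C1CCC(=O)C(CCC(=O)[C@@H]2COC(C)(C)O2)C1(C)C | intermediate
10 | methyl 3-{3-[(4R)-2,2-dimethyl-1,3-dioxolan-4-yl]but-3-en-1-yl}-2,2-dimethyl-4-oxocyclohexane-1-carboxylate (C3 and C5 epimers) | COC(=O)C1CCC(=O)C(CCC(=C)[C@@H]2COC(C)(C)O2)C1(C)C | intermediate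
11 | methyl 3-[(4R)-4,5-dihydroxy-3-methylidenepentyl]-2,2-dimethyl-4-oxocyclohexane-1-carboxylate (not isolated) | COC(=O)C1CCC(=O)C(CCC(=C)[C@@H](O)CO)C1(C)C | intermediate
12 | (5S,9R,10S) bridged ketal: C10 bonded to O–C9 and O–C12, C8 methylidene, C3 CO2Me (C3 epimers) | C=C1CC[C@H]2C(C)(C)C(C(=O)OC)CC[C@]2(O3)O[C@H]1C3 | intermediate
13 | methyl (2R,5aS,9aS)-2-(hydroxymethyl)-6,6,9a-trimethyl-3-methylidenedecahydro-1-benzoxepine-7-carboxylate (C3 epimers) | C=C1CC[C@H]2C(C)(C)C(C(=O)OC)CC[C@]2(C)O[C@H]1CO | intermediate
14 | (2R,5aS,9aS)-2-(hydroxymethyl)-6,6,9a-trimethyl-3-methylidenedecahydro-1-benzoxepine-7-carboxylic acid (C3 epimers) | C=C1CC[C@H]2C(C)(C)C(C(=O)O)CC[C@]2(C)O[C@H]1CO | intermediate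
15 | α-hydroperoxy acid at C3 (not isolated) | C=C1CC[C@H]2C(C)(C)C(OO)(C(=O)O)CC[C@]2(C)O[C@H]1CO | intermediate
16 | (2R,5aS,9aS)-2-(hydroxymethyl)-6,6,9a-trimethyl-3-methylideneoctahydro-1-benzoxepin-7(2H)-one | C=C1CC[C@H]2C(C)(C)C(=O)CC[C@]2(C)O[C@H]1CO | intermediate
17 | (2R,5aS,7R,9aS)-2-(hydroxymethyl)-6,6,9a-trimethyl-3-methylidenedecahydro-1-benzoxepin-7-ol | C=C1CC[C@H]2C(C)(C)[C@H](O)CC[C@]2(C)O[C@H]1CO | intermediate
18 | (2R,5aS,7S,9aS)-7-bromo-2-(bromomethyl)-6,6,9a-trimethyl-3-methylidenedecahydro-1-benzoxepine | C=C1CC[C@H]2C(C)(C)[C@@H](Br)CC[C@]2(C)O[C@H]1CBr | intermediate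
19 | (2R,4R,5aS,7S,9aS)-7-bromo-2-(bromomethyl)-6,6,9a-trimethyl-3-methylidenedecahydro-1-benzoxepin-4-ol | C=C1[C@H](O)C[C@H]2C(C)(C)[C@@H](Br)CC[C@]2(C)O[C@H]1CBr | target

Total step count: 13. Longest linear sequence: 11 steps (steps 1, 2 and 5–13); steps 3 and 4 make the side-chain enone 7.

Steps most likely to fail

Step 7. The acid-mediated equilibration at the ring-fusion carbon C5 may stall, or the thermodynamic bias between the trans- and cis-fused ketals may be too small. The fallback sets C5 under reagent control before the ketal is closed; it sets out from 10 and comes back at 12. Compound 10 is converted under thermodynamic conditions (TMSCl, NaI, Et3N, MeCN) into the more substituted trimethylsilyl enol ether F1. F1 is protonated at −78 °C by a Lewis acid-assisted chiral Brønsted acid, the SnCl4 complex of the enantiomer of 2-hydroxy-2′-methoxy-1,1′-binaphthyl that gives the (5S) ketone F2. Ketalisation of F2 under non-equilibrating conditions (PPTS, wet CH2Cl2, 25 °C) should then give 12 without touching C5.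

Step 8. Methyl transfer to the oxocarbenium ion may occur from the equatorial face (loss of ion-pair control), or the ring C10–O bond may be cleaved instead of the bridge bond. The fallback uses the ketal only as the device that fixed C5 and closes the oxepane by C–O bond formation; it sets out from 12 and comes back at 13. Hydrolysis (aq. HCl, THF, 25 °C) gives the (5S) keto diol F3. Non-basic methylenation (Cp2TiMe2, PhMe, 70 °C) gives the diene diol F4. Acid-catalysed Markovnikov hydroalkoxylation (Tf2NH 5 mol %, CH2Cl2, −40 °C) of the electron-richer C10 methylidene by the C9 hydroxyl should give 13, the oxygen entering equatorially, anti to the axial C4 methyl.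

Step 12. Displacement at the neopentyl C3 may be overtaken by E2 elimination towards C2 or by a Wagner–Meerwein methyl shift from C4 at the temperature the oxyphosphonium ion needs. The fallback separates the two brominations and replaces in-situ phosphonium activation by an isolated sulfonate; it sets out from 17 and comes back at 18. CBr4/PPh3 at 0 °C converts only the primary alcohol and gives the bromo alcohol F5. The axial C3 alcohol is isolated as its mesylate F6 (MsCl, Et3N, CH2Cl2, 0 °C). Displacement with LiBr in butanone at 80 °C (SN2, inversion) should give 18.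

Further compounds

F1 | step 7 | trimethylsilyl enol ether (C10=C5) of 10 | COC(=O)C1CCC(O[Si](C)(C)C)=C(CCC(=C)[C@@H]2COC(C)(C)O2)C1(C)C
F2 | step 7 | (5S) epimer of 10 (C5 as in 13; C3 epimers) | COC(=O)C1CCC(=O)[C@@H](CCC(=C)[C@@H]2COC(C)(C)O2)C1(C)C
F3 | step 8 | (5S) keto diol (single C5 epimer of 11) | COC(=O)C1CCC(=O)[C@@H](CCC(=C)[C@@H](O)CO)C1(C)C
F4 | step 8 | diene diol with C10 methylidene (C5 as in 13) | COC(=O)C1CCC(=C)[C@@H](CCC(=C)[C@@H](O)CO)C1(C)C
F5 | step 12 | (2R,5aS,7R,9aS)-2-(bromomethyl)-6,6,9a-trimethyl-3-methylidenedecahydro-1-benzoxepin-7-ol | C=C1CC[C@H]2C(C)(C)[C@H](O)CC[C@]2(C)O[C@H]1CBr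
F6 | step 12 | C3 methanesulfonate of F5 | C=C1CC[C@H]2C(C)(C)[C@H](OS(C)(=O)=O)CC[C@]2(C)O[C@H]1CBr
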